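**Assumption:** the target has no stereocentre and is achiral, so the "single enantiomer" is simply the one structure drawn; the flavanone intermediate is used as the racemate because its only stereocentre is erased in the key step.

**Retrosynthetic overview**
1. Target 10 ⇐ 5,7-di-O-benzyl isoflavone 9 by hydrogenolysis (last step).
2. Key step: 9 ⇐ flavanone 8 by oxidative 2,3-aryl shift with trivalent iodine (isoflavone-synthase mimic). The C3–aryl bond is made by migration, not by a deoxybenzoin or a cross-coupling.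
3. 8 ⇐ acetophenone 5 + 2,3,4-trimethoxybenzaldehyde 6 (Claisen–Schmidt, then oxa-Michael). Ring C closes on the only free phenol, which fixes the 6-OMe (not 8-OMe) pattern.
4. 5 ⇐ phloroacetophenone 1 by 4,6-dibenzylation, Elbs para-hydroxylation and O-methylation.
5. Ring order: rings A and B are bought; ring C is formed in step 4 and rearranged in step 5.

**Step 1**
Reactants: 1 1-(2,4,6-trihydroxyphenyl)ethanone (phloroacetophenone)
Product: 2 1-[2,4-bis(benzyloxy)-6-hydroxyphenyl]ethanone
Conditions: BnBr (2.1 equiv), K2CO3 (2.2 equiv), DMF, 0 °C to rt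
Reagents that add atoms: benzyl bromide, BrCc1ccccc1
Why: Williamson ether synthesis in which the 4-OH and one ortho OH are benzylated, while the last OH is locked in a hydrogen bond to the ketone and reacts far more slowly, so the reaction stops at the dibenzyl ether.

**Step 2**
Reactants: 2 1-[2,4-bis(benzyloxy)-6-hydroxyphenyl]ethanone
Product: 4 1-[2,4-bis(benzyloxy)-3,6-dihydroxyphenyl]ethanone, via potassium aryl sulfate 3 (not isolated)
Conditions: K2S2O8 (1.1 equiv), aq KOH, pyridine, 0 °C to rt; then 2 M HCl, 80 °C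
Reagents that add atoms: potassium peroxodisulfate, [K+].[K+].[O-]S(=O)(=O)OOS(=O)(=O)[O-]
Why: Elbs persulfate oxidation, in which the phenolate attacks the peroxide oxygen through its free para carbon to give the aryl sulfate, which acid then hydrolyses to the hydroquinone; benzyl ethers survive both stages.

**Step 3**
Reactants: 4 1-[2,4-bis(benzyloxy)-3,6-dihydroxyphenyl]ethanone
Product: 5 1-[2,4-bis(benzyloxy)-6-hydroxy-3-methoxyphenyl]ethanone
Conditions: MeI (1.1 equiv), K2CO3 (1.1 equiv), acetone, reflux, under N2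
Reagents that add atoms: iodomethane, CI
Why: Williamson O-methylation that is selective because the 6-OH is chelated to the ketone and much less nucleophilic than the new 3-OH, so one equivalent of MeI caps only the 3-OH.

**Step 4**
Reactants: 5 1-[2,4-bis(benzyloxy)-6-hydroxy-3-methoxyphenyl]ethanone; 6 2,3,4-trimethoxybenzaldehyde
Product: 8 rac-5,7-bis(benzyloxy)-6-methoxy-2-(2,3,4-trimethoxyphenyl)-2,3-dihydro-4H-chromen-4-one, via 2'-hydroxychalcone 7 (not isolated)
Conditions: KOH (50% aq, excess), EtOH/THF, rt, 48 h; then AcOH to pH 6, reflux, 12 h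
Reagents that add atoms: none
Why: Claisen–Schmidt aldol condensation gives the E-chalcone, and in the acetate buffer formed on quenching the single free phenol closes ring C by 6-endo oxa-Michael addition (the 6'-benzyloxy group twists the chalcone and favours the flavanone); C2 is formed racemic and is destroyed in step 5.

**Step 5**
Reactants: 8 rac-5,7-bis(benzyloxy)-6-methoxy-2-(2,3,4-trimethoxyphenyl)-2,3-dihydro-4H-chromen-4-one
Product: 9 5,7-bis(benzyloxy)-6-methoxy-3-(2,3,4-trimethoxyphenyl)-4H-chromen-4-one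
Conditions: PhI(OH)OTs (1.2 equiv), TsOH·H2O (0.1 equiv), MeCN, 60 °C
Reagents that add atoms: none
Why: Oxidative 2,3-aryl migration of a flavanone with a trivalent-iodine reagent, in which the enol attacks iodine at C3, the electron-rich 2,3,4-trimethoxyphenyl group shifts from C2 to C3 through a phenonium ion as PhI leaves, and the O1-stabilised C2 cation loses H-3 to give the isoflavone; MeCN keeps the C4 ketone unketalised, which shuts off ring contraction by migration of ring A.

**Step 6**
Reactants: 9 5,7-bis(benzyloxy)-6-methoxy-3-(2,3,4-trimethoxyphenyl)-4H-chromen-4-one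
Product: 10 5,7-dihydroxy-6-methoxy-3-(2,3,4-trimethoxyphenyl)-4H-chromen-4-one
Conditions: H2 (1 atm), Pd/C (10 wt% Pd on carbon), EtOAc/MeOH, rt, stopped after 2 equiv H2
Reagents that add atoms: none
Why: Catalytic hydrogenolysis cleaves both benzylic C–O bonds while the methyl ethers are inert and the vinylogous-ester C2=C3 bond is reduced much more slowly; no base or strong acid is present, so the 6-OMe/8-OMe ring-opening isomerisation cannot occur.

**Compound list**
1 | 1-(2,4,6-trihydroxyphenyl)ethanone | CC(=O)c1c(O)cc(O)cc1O | starting material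
2 | 1-[2,4-bis(benzyloxy)-6-hydroxyphenyl]ethanone | CC(=O)c1c(O)cc(OCc2ccccc2)cc1OCc1ccccc1 | intermediate
3 | potassium 3-acetyl-2,6-bis(benzyloxy)-4-hydroxyphenyl sulfate | CC(=O)c1c(O)cc(OCc2ccccc2)c(OS(=O)(=O)[O-])c1OCc1ccccc1.[K+] | intermediate (not isolated)
4 | 1-[2,4-bis(benzyloxy)-3,6-dihydroxyphenyl]ethanone | CC(=O)c1c(O)cc(OCc2ccccc2)c(O)c1OCc1ccccc1 | intermediate
5 | 1-[2,4-bis(benzyloxy)-6-hydroxy-3-methoxyphenyl]ethanone | CC(=O)c1c(O)cc(OCc2ccccc2)c(OC)c1OCc1ccccc1 | intermediate
6 | 2,3,4-trimethoxybenzaldehyde | COc1ccc(C=O)c(OC)c1OC | starting material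
7 | (E)-1-[2,4-bis(benzyloxy)-6-hydroxy-3-methoxyphenyl]-3-(2,3,4-trimethoxyphenyl)prop-2-en-1-one | COc1ccc(/C=C/C(=O)c2c(O)cc(OCc3ccccc3)c(OC)c2OCc2ccccc2)c(OC)c1OC | intermediate (not isolated)
8 | rac-5,7-bis(benzyloxy)-6-methoxy-2-(2,3,4-trimethoxyphenyl)-2,3-dihydro-4H-chromen-4-one (racemate) | COc1ccc(C2CC(=O)c3c(OCc4ccccc4)c(OC)c(OCc4ccccc4)cc3O2)c(OC)c1OC | intermediate
9 | 5,7-bis(benzyloxy)-6-methoxy-3-(2,3,4-trimethoxyphenyl)-4H-chromen-4-one | COc1ccc(-c2coc3cc(OCc4ccccc4)c(OC)c(OCc4ccccc4)c3c2=O)c(OC)c1OC | intermediate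
10 | 5,7-dihydroxy-6-methoxy-3-(2,3,4-trimethoxyphenyl)-4H-chromen-4-one (achiral) | COc1ccc(-c2coc3cc(O)c(OC)c(O)c3c2=O)c(OC)c1OC | target

**Totals**
Total step count: 6. Longest linear sequence: 6 steps (1 to 10); aldehyde 6 is bought.

**Three steps most likely to fail, with fallbacks**

Step 5 (aryl shift) is the riskiest. The competing outcomes are dehydrogenation to the 2-aryl flavone and attack of the iodine reagent on the electron-rich C8 or C5' positions to give iodonium salts. The fallback gives up the migration and sets out from 5, coming back at 9. Compound 5 is heated with N,N-dimethylformamide dimethyl acetal (toluene, 95 °C) to give the enaminone (E)-1-[2,4-bis(benzyloxy)-6-hydroxy-3-methoxyphenyl]-3-(dimethylamino)prop-2-en-1-one F1. I2 in CHCl3 at rt closes the pyranone with loss of dimethylamine and iodinates C3, giving 5,7-bis(benzyloxy)-3-iodo-6-methoxy-4H-chromen-4-one F2. Suzuki–Miyaura coupling of F2 with commercial (2,3,4-trimethoxyphenyl)boronic acid (COc1ccc(B(O)O)c(OC)c1OC), using Pd(PPh3)4 (a zerovalent palladium complex) and K2CO3 in dioxane/H2O at 85 °C, gives 9.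

Step 2 (Elbs oxidation) typically gives only modest yield, and the hydroquinone 4 is air-sensitive. The fallback sets out from 2 and comes back at 5, skipping 4 and step 3. Oxidative dearomatisation of 2 with PhI(OAc)2 (2.2 equiv) in MeOH at 0 °C adds methanol twice at the para carbon to give the quinone monoketal 2-acetyl-3,5-bis(benzyloxy)-4,4-dimethoxycyclohexa-2,5-dien-1-one F3. Reduction of F3 with Zn dust in AcOH at rt expels one methanol, rearomatises the ring and delivers the para-methoxyphenol 5 directly.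

Step 4 may stall at the chalcone if the hindered oxa-Michael closure does not go to completion. The fallback sets out from 7, which is then isolated by cold acidification after the aldol stage, and comes back at 9, skipping 8 and step 5. Acetylation (Ac2O, pyridine, DMAP, rt) masks the oxidisable para-methoxyphenol as 3,5-bis(benzyloxy)-4-methoxy-2-[(E)-3-(2,3,4-trimethoxyphenyl)prop-2-enoyl]phenyl acetate F4. An open-chain oxidative 1,2-aryl shift with PhI(OH)OTs in MeOH at rt moves the trimethoxyphenyl group to the α-carbon and gives the keto acetal rac-3,5-bis(benzyloxy)-2-[3,3-dimethoxy-2-(2,3,4-trimethoxyphenyl)propanoyl]-4-methoxyphenyl acetate F5. Treating F5 with K2CO3 in MeOH removes the acetate, and HCl in MeOH at 60 °C then closes ring C onto the acetal carbon with loss of methanol to give 9.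

**Further compounds**
F1 | step 5 | (E)-1-[2,4-bis(benzyloxy)-6-hydroxy-3-methoxyphenyl]-3-(dimethylamino)prop-2-en-1-one | CN(C)/C=C/C(=O)c1c(O)cc(OCc2ccccc2)c(OC)c1OCc1ccccc1
F2 | step 5 | 5,7-bis(benzyloxy)-3-iodo-6-methoxy-4H-chromen-4-one | COc1c(OCc2ccccc2)cc2occ(I)c(=O)c2c1OCc1ccccc1
F3 | step 2 | 2-acetyl-3,5-bis(benzyloxy)-4,4-dimethoxycyclohexa-2,5-dien-1-one | CC(=O)C1=C(OCc2ccccc2)C(OC)(OC)C(OCc2ccccc2)=CC1=O
F4 | step 4 | 3,5-bis(benzyloxy)-4-methoxy-2-[(E)-3-(2,3,4-trimethoxyphenyl)prop-2-enoyl]phenyl acetate | COc1ccc(/C=C/C(=O)c2c(OC(C)=O)cc(OCc3ccccc3)c(OC)c2OCc2ccccc2)c(OC)c1OC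
F5 | step 4 | rac-3,5-bis(benzyloxy)-2-[3,3-dimethoxy-2-(2,3,4-trimethoxyphenyl)propanoyl]-4-methoxyphenyl acetate | COc1ccc(C(C(OC)OC)C(=O)c2c(OC(C)=O)cc(OCc3ccccc3)c(OC)c2OCc2ccccc2)c(OC)c1OC
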